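## Retrosynthetic overview

1. The all-E triene is cut between the two ring-side alkenes: Stille coupling of an (E)-vinylstannane (from a ring ethynyl group) with a (2E,4E)-5-bromodienamide carrying the aminocyclopentenone unit.
2. The ring enamide N–C bond is cut next: Cu-catalysed amidation of an α-iodoenone with (2E,4R)-2,4-dimethyloct-2-enamide (stereocentre from asymmetric hydrogenation of an achiral enoic acid, then Wittig).
3. Both ring stereocentres come from one organocatalytic desymmetrising boronic-acid oxa-Michael addition (formal syn-hydration) of an achiral 4-alkynyl p-quinol; the phenylboronate then protects the cis-diol.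
4. The p-quinol comes from acetylide addition to p-benzoquinone monoketal and ketal hydrolysis.
5. Rings: both carbocycles are bought intact; the only ring closed is the temporary dioxaborolane (step 2), opened again in step 9.

Assumption: all compounds marked "starting material" are catalogue items (2 as a THF solution, 20 as the hydrochloride).
Assumption: the sense of induction in step 2 is assigned by analogy and checked on the first run; the quinine-derived pseudo-enantiomeric catalyst is used if the opposite series forms. The enantiomer of the ligand in step 4 is chosen so that the R acid is formed, which is also checked on the first run.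

## Route

Step 1
Reactants: 1 4,4-dimethoxycyclohexa-2,5-dien-1-one; 2 lithium (trimethylsilyl)acetylide
Product: 4 4-hydroxy-4-[(trimethylsilyl)ethynyl]cyclohexa-2,5-dien-1-one, via ketal carbinol 3 (not isolated)
Conditions: 2 (0.5 M in THF, 1.1 equiv), THF, −78 °C; then 1 M aq. HCl, acetone, 0 °C → rt
Reagents that add atoms: water, O
Why: 1,2-addition of the acetylide to the only carbonyl of the quinone monoketal, then acid-catalysed ketal hydrolysis, gives the achiral (Cs-symmetric) p-quinol.

Step 2
Reactants: 4 4-hydroxy-4-[(trimethylsilyl)ethynyl]cyclohexa-2,5-dien-1-one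
Product: 6 (3aR,7aR)-2-phenyl-3a-[(trimethylsilyl)ethynyl]-7,7a-dihydro-1,3,2-benzodioxaborol-6(3aH)-one, via boronic hemiester 5 (not isolated)
Conditions: PhB(OH)2 (1.3 equiv), epi-9-amino-9-deoxyquinidine N-[3,5-bis(trifluoromethyl)phenyl]thiourea (10 mol %), 4 Å MS, toluene, 0 °C → rt
Reagents that add atoms: phenylboronic acid, OB(O)c1ccccc1
Why: Proposed new method: an enantioselective desymmetrising formal syn-hydration of a p-quinol, in which phenylboronic acid condenses reversibly with the tertiary OH to a boronic hemiester, the quinuclidine nitrogen of the bifunctional cinchona thiourea coordinates boron (making the B–OH oxygen nucleophilic) while the thiourea hydrogen-bonds the dienone carbonyl, so the B–OH oxygen is delivered intramolecularly (5-exo-trig oxa-Michael) to one of the two enantiotopic enone β-carbons, which sets the quaternary and the secondary carbinol centres at once and forces them cis through the five-membered dioxaborolane; the closest known reaction types are the amine–thiourea-catalysed boronic-acid-hemiester oxa-Michael addition of acyclic γ-hydroxy enones and the desymmetrising oxa-Michael reactions of p-quinols with acetal- or peroxide-tethered oxygen nucleophiles.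

Step 3
Reactants: 6 (3aR,7aR)-2-phenyl-3a-[(trimethylsilyl)ethynyl]-7,7a-dihydro-1,3,2-benzodioxaborol-6(3aH)-one
Product: 7 (3aR,7aR)-5-iodo-2-phenyl-3a-[(trimethylsilyl)ethynyl]-7,7a-dihydro-1,3,2-benzodioxaborol-6(3aH)-one
Conditions: I2 (2 equiv), pyridine/CH2Cl2 (1:1), 0 °C → rt, dark
Reagents that add atoms: iodine, II
Why: Johnson α-iodination (pyridine conjugate addition, enolate iodination, E1cB loss of pyridine) functionalises only the enone α-carbon and leaves the silyl alkyne, the boronate and both stereocentres untouched.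

Step 4
Reactants: 8 (E)-2-methylhex-2-enoic acid
Product: 9 (R)-2-methylhexanoic acid
Conditions: H2 (6 bar), [Ir(cod)(SIPHOX)]BArF (0.5 mol %; the appropriate ligand enantiomer, with like axial and central configurations), Et3N (0.5 equiv), MeOH, rt
Reagents that add atoms: none
Why: Carboxylate-directed Ir-catalysed asymmetric hydrogenation of an α-methyl-β-alkyl acrylic acid; the chiral P,N-ligand selects the alkene face and sets the methyl-bearing centre as R.

Step 5
Reactants: 9 (R)-2-methylhexanoic acid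
Product: 10 (R)-2-methylhexan-1-ol
Conditions: BH3·SMe2 (1.5 equiv), THF, 0 °C → rt; MeOH, aq. work-up
Reagents that add atoms: none
Why: Borane reduction of the carboxylic acid proceeds without enolisation, so the α-stereocentre is kept.

Step 6
Reactants: 10 (R)-2-methylhexan-1-ol; 11 ethyl 2-(triphenylphosphoranylidene)propanoate
Product: 13 ethyl (2E,4R)-2,4-dimethyloct-2-enoate, via (R)-2-methylhexanal 12 (not isolated)
Conditions: TEMPO (10 mol %), PhI(OAc)2 (1.1 equiv), CH2Cl2, rt; then 11 (1.3 equiv), rt → 35 °C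
Reagents that add atoms: none
Why: TEMPO/PhI(OAc)2 oxidation gives the epimerisable α-branched aldehyde under near-neutral conditions and the stabilised ylide traps it in the same flask (Wittig reaction) as the E-trisubstituted enoate.

Step 7
Reactants: 13 ethyl (2E,4R)-2,4-dimethyloct-2-enoate
Product: 14 (2E,4R)-2,4-dimethyloct-2-enamide
Conditions: Me3Al (3 equiv), NH4Cl (3 equiv), toluene, 0 → 50 °C; dil. HCl work-up
Reagents that add atoms: ammonium chloride, [NH4+].[Cl-]
Why: Weinreb aminolysis with the aluminium amide made from Me3Al and NH4Cl converts the hindered conjugated ester into the primary amide without conjugate addition or alkene isomerisation.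

Step 8
Reactants: 7 (3aR,7aR)-5-iodo-2-phenyl-3a-[(trimethylsilyl)ethynyl]-7,7a-dihydro-1,3,2-benzodioxaborol-6(3aH)-one; 14 (2E,4R)-2,4-dimethyloct-2-enamide
Product: 15 (2E,4R)-N-[(3aR,7aR)-6-oxo-2-phenyl-3a-[(trimethylsilyl)ethynyl]-3a,6,7,7a-tetrahydro-1,3,2-benzodioxaborol-5-yl]-2,4-dimethyloct-2-enamide
Conditions: CuI (10 mol %), MeNHCH2CH2NHMe (20 mol %), Cs2CO3 (1.5 equiv), 14 (1.2 equiv), THF, 50 °C, Ar
Reagents that add atoms: none
Why: Goldberg–Buchwald Cu(I)/diamine amidation of the activated vinyl iodide with the primary amide forms the enamide C–N bond; the alkyne is silyl-capped so no copper acetylide can form.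

Step 9
Reactants: 15 (2E,4R)-N-[(3aR,7aR)-6-oxo-2-phenyl-3a-[(trimethylsilyl)ethynyl]-3a,6,7,7a-tetrahydro-1,3,2-benzodioxaborol-5-yl]-2,4-dimethyloct-2-enamide
Product: 16 (2E,4R)-N-[(3R,4R)-3-ethynyl-3,4-dihydroxy-6-oxocyclohex-1-en-1-yl]-2,4-dimethyloct-2-enamide
Conditions: TBAF/AcOH (1:1, 1.5 equiv), THF, 0 °C; then pinacol (5 equiv), MeOH, rt
Reagents that add atoms: none
Why: Buffered fluoride protodesilylates the alkyne and boron is passed to pinacol by transesterification, so the cis-diol is freed without the base that would trigger β-elimination or retro-aldol of the β-hydroxy ketone.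

Step 10
Reactants: 17 glutaconaldehyde potassium salt
Product: 18 (2E,4E)-5-bromopenta-2,4-dienal
Conditions: Ph3PBr2 (1.1 equiv), CH2Cl2, 0 °C → rt; then cat. I2 (equilibration to E,E)
Reagents that add atoms: triphenylphosphine dibromide, BrP(Br)(c1ccccc1)(c1ccccc1)c1ccccc1
Why: O-phosphonium activation of the dienolate followed by bromide addition–elimination (vinylogous Appel-type deoxybromination) gives the bromodienal, which settles as the E,E isomer.

Step 11
Reactants: 18 (2E,4E)-5-bromopenta-2,4-dienal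
Product: 19 (2E,4E)-5-bromopenta-2,4-dienoic acid
Conditions: NaClO2, NaH2PO4, 2-methyl-2-butene, t-BuOH/H2O, 0 °C → rt
Reagents that add atoms: sodium chlorite, [Na+].[O-]Cl=O
Why: Pinnick oxidation converts the enal into the acid without touching the bromodiene.

Step 12
Reactants: 19 (2E,4E)-5-bromopenta-2,4-dienoic acid; 20 2-amino-3-hydroxycyclopent-2-en-1-one hydrochloride
Product: 22 (2E,4E)-5-bromo-N-(2-hydroxy-5-oxocyclopent-1-en-1-yl)penta-2,4-dienamide, via bromodienoyl chloride 21 (not isolated)
Conditions: (COCl)2 (1.2 equiv), cat. DMF, CH2Cl2, 0 °C; then 20, Et3N (3.2 equiv), THF, 0 °C → rt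
Reagents that add atoms: none
Why: Acid chloride N-acylation of the aminocyclopentenone; any O-acyl enol ester formed first rearranges to the more stable amide under the basic conditions.

Step 13
Reactants: 16 (2E,4R)-N-[(3R,4R)-3-ethynyl-3,4-dihydroxy-6-oxocyclohex-1-en-1-yl]-2,4-dimethyloct-2-enamide; 22 (2E,4E)-5-bromo-N-(2-hydroxy-5-oxocyclopent-1-en-1-yl)penta-2,4-dienamide
Product: 24 (2E,4R)-N-[(3S,4R)-3,4-dihydroxy-3-[(1E,3E,5E)-7-[(2-hydroxy-5-oxocyclopent-1-en-1-yl)amino]-7-oxohepta-1,3,5-trien-1-yl]-6-oxocyclohex-1-en-1-yl]-2,4-dimethyloct-2-enamide, via E-vinylstannane 23 (not isolated)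
Conditions: Bu3SnH (1.1 equiv, slow addition), PdCl2(PPh3)2 (3 mol %), THF, 0 °C; then 22 (1.3 equiv), PdCl2(MeCN)2 (5 mol %), DMF, rt, dark
Reagents that add atoms: none
Why: Pd-catalysed syn-hydrostannation of the hindered terminal propargylic alcohol puts tin on the distal carbon (E-stannane), and Stille coupling with the E,E-bromodienamide at room temperature under neutral conditions keeps all alkene geometries and both carbinol centres (the 3R → 3S change is only a CIP priority change).

## Compound list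

1 | 4,4-dimethoxycyclohexa-2,5-dien-1-one | COC1(OC)C=CC(=O)C=C1 | starting material
2 | lithium (trimethylsilyl)acetylide | [Li]C#C[Si](C)(C)C | starting material
3 | 4,4-dimethoxy-1-[(trimethylsilyl)ethynyl]cyclohexa-2,5-dien-1-ol | C[Si](C)(C)C#CC1(O)C=CC(OC)(OC)C=C1 | intermediate
4 | 4-hydroxy-4-[(trimethylsilyl)ethynyl]cyclohexa-2,5-dien-1-one | C[Si](C)(C)C#CC1(O)C=CC(=O)C=C1 | intermediate
5 | 4-oxo-1-[(trimethylsilyl)ethynyl]cyclohexa-2,5-dien-1-yl hydrogen phenylboronate | C[Si](C)(C)C#CC1(OB(O)c2ccccc2)C=CC(=O)C=C1 | intermediate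
6 | (3aR,7aR)-2-phenyl-3a-[(trimethylsilyl)ethynyl]-7,7a-dihydro-1,3,2-benzodioxaborol-6(3aH)-one | O=C1C=C[C@@](O2)(C#C[Si](C)(C)C)[C@H](OB2c3ccccc3)C1 | intermediate
7 | (3aR,7aR)-5-iodo-2-phenyl-3a-[(trimethylsilyl)ethynyl]-7,7a-dihydro-1,3,2-benzodioxaborol-6(3aH)-one | O=C1C(I)=C[C@@](O2)(C#C[Si](C)(C)C)[C@H](OB2c3ccccc3)C1 | intermediate
8 | (E)-2-methylhex-2-enoic acid | CCC/C=C(\C)C(=O)O | starting material
9 | (R)-2-methylhexanoic acid | CCCC[C@@H](C)C(=O)O | intermediate
10 | (R)-2-methylhexan-1-ol | CCCC[C@@H](C)CO | intermediate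
11 | ethyl 2-(triphenylphosphoranylidene)propanoate | CCOC(=O)C(C)=P(c1ccccc1)(c1ccccc1)c1ccccc1 | starting material
12 | (R)-2-methylhexanal | CCCC[C@@H](C)C=O | intermediate
13 | ethyl (2E,4R)-2,4-dimethyloct-2-enoate | CCCC[C@@H](C)/C=C(\C)C(=O)OCC | intermediate
14 | (2E,4R)-2,4-dimethyloct-2-enamide | CCCC[C@@H](C)/C=C(\C)C(N)=O | intermediate
15 | (2E,4R)-N-[(3aR,7aR)-6-oxo-2-phenyl-3a-[(trimethylsilyl)ethynyl]-3a,6,7,7a-tetrahydro-1,3,2-benzodioxaborol-5-yl]-2,4-dimethyloct-2-enamide | O=C1C(NC(=O)/C(C)=C/[C@H](C)CCCC)=C[C@@](O2)(C#C[Si](C)(C)C)[C@H](OB2c3ccccc3)C1 | intermediate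
16 | (2E,4R)-N-[(3R,4R)-3-ethynyl-3,4-dihydroxy-6-oxocyclohex-1-en-1-yl]-2,4-dimethyloct-2-enamide | O=C1C(NC(=O)/C(C)=C/[C@H](C)CCCC)=C[C@@](O)(C#C)[C@H](O)C1 | intermediate
17 | glutaconaldehyde potassium salt (potassium (1E,3E)-5-oxopenta-1,3-dien-1-olate) | [K+].[O-]/C=C/C=C/C=O | starting material
18 | (2E,4E)-5-bromopenta-2,4-dienal | O=C/C=C/C=C/Br | intermediate
19 | (2E,4E)-5-bromopenta-2,4-dienoic acid | OC(=O)/C=C/C=C/Br | intermediate
20 | 2-amino-3-hydroxycyclopent-2-en-1-one hydrochloride | Cl.NC1=C(O)CCC1=O | starting material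
21 | (2E,4E)-5-bromopenta-2,4-dienoyl chloride | ClC(=O)/C=C/C=C/Br | intermediate
22 | (2E,4E)-5-bromo-N-(2-hydroxy-5-oxocyclopent-1-en-1-yl)penta-2,4-dienamide | Br/C=C/C=C/C(=O)NC1=C(O)CCC1=O | intermediate
23 | (2E,4R)-N-[(3R,4R)-3,4-dihydroxy-6-oxo-3-[(E)-2-(tributylstannyl)ethenyl]cyclohex-1-en-1-yl]-2,4-dimethyloct-2-enamide | O=C1C(NC(=O)/C(C)=C/[C@H](C)CCCC)=C[C@@](O)(/C=C/[Sn](CCCC)(CCCC)CCCC)[C@H](O)C1 | intermediate
24 | (2E,4R)-N-[(3S,4R)-3,4-dihydroxy-3-[(1E,3E,5E)-7-[(2-hydroxy-5-oxocyclopent-1-en-1-yl)amino]-7-oxohepta-1,3,5-trien-1-yl]-6-oxocyclohex-1-en-1-yl]-2,4-dimethyloct-2-enamide (CNP0154433.2) | CCCC[C@@H](C)/C=C(\C)C(=O)NC1=C[C@@](O)(/C=C/C=C/C=C/C(=O)NC2=C(O)CCC2=O)[C@H](O)CC1=O | target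

## Step count and risks

Total step count: 13. Longest linear sequence: 7 steps (4, 5, 6, 7, 8, 9, 13); the core branch is 6 steps (1, 2, 3, 8, 9, 13).

Three steps most likely to fail:

Step 2 (the proposed new step). The tertiary alcohol may form the boronic hemiester poorly, an uncatalysed background cyclisation or a reversible retro-oxa-Michael reaction may erode the ee, and the facial sense is not yet known. Fallback with known chemistry: setting out from 4, a chiral phosphoric acid (TRIP type, 5 mol %) catalysed acetalisation/oxa-Michael cascade with 4-methoxybenzaldehyde (4 Å MS, toluene) gives the cis-fused p-methoxybenzylidene acetal F1. PPTS in wet MeOH frees the diol F2, and condensation of F2 with PhB(OH)2 (MgSO4, CH2Cl2) comes back to the route at 6.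

Step 8. Caesium carbonate at 50 °C may cause β-elimination (retro-oxa-Michael) of the β-boryloxy ketone, phenyl transfer from boron to copper, or partial C–Si cleavage. Fallback: setting out from 7, Cu(I)/L-proline-catalysed azidation (NaN3, DMSO, 40 °C) gives the 2-azidoenone F3, and Staudinger reduction (PPh3, THF, then H2O) gives the 2-aminoenone F4. N-Acylation of F4 with the acid chloride F6 (pyridine, CH2Cl2, 0 °C) comes back to the route at 15; F6 is made from ester 13 by LiOH hydrolysis to the acid F5 and treatment with (COCl)2/cat. DMF.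

Step 13. The hydrostannation may give some internal (α) stannane or Pd–H conjugate reduction of the amido-enone, and the free diol/polyene product is sensitive to acid, base and light. Fallback: setting out from 16, Lindlar semi-hydrogenation (H2, Pd/CaCO3–Pb, quinoline, EtOAc) gives the vinyl carbinol F7. A Heck reaction of F7 with 22 under Jeffery conditions (Pd(OAc)2, n-Bu4NCl, NaHCO3, DMF, 40 °C) builds the E,E,E-triene and comes back to the route at 24.

## Further compounds

F1 | step 2 | (3aR,7aR)-2-(4-methoxyphenyl)-3a-[(trimethylsilyl)ethynyl]-7,7a-dihydro-1,3-benzodioxol-6(3aH)-one (acetal carbon not assigned) | O=C1C=C[C@@](O2)(C#C[Si](C)(C)C)[C@H](OC2c3ccc(OC)cc3)C1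
F2 | step 2 | (4R,5R)-4,5-dihydroxy-4-[(trimethylsilyl)ethynyl]cyclohex-2-en-1-one | O=C1C=C[C@@](O)(C#C[Si](C)(C)C)[C@H](O)C1
F3 | step 8 | (3aR,7aR)-5-azido-2-phenyl-3a-[(trimethylsilyl)ethynyl]-7,7a-dihydro-1,3,2-benzodioxaborol-6(3aH)-one | O=C1C(N=[N+]=[N-])=C[C@@](O2)(C#C[Si](C)(C)C)[C@H](OB2c3ccccc3)C1
F4 | step 8 | (3aR,7aR)-5-amino-2-phenyl-3a-[(trimethylsilyl)ethynyl]-7,7a-dihydro-1,3,2-benzodioxaborol-6(3aH)-one | O=C1C(N)=C[C@@](O2)(C#C[Si](C)(C)C)[C@H](OB2c3ccccc3)C1
F5 | step 8 | (2E,4R)-2,4-dimethyloct-2-enoic acid | CCCC[C@@H](C)/C=C(\C)C(=O)O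
F6 | step 8 | (2E,4R)-2,4-dimethyloct-2-enoyl chloride | CCCC[C@@H](C)/C=C(\C)C(=O)Cl
F7 | step 13 | (2E,4R)-N-[(3S,4R)-3-ethenyl-3,4-dihydroxy-6-oxocyclohex-1-en-1-yl]-2,4-dimethyloct-2-enamide | O=C1C(NC(=O)/C(C)=C/[C@H](C)CCCC)=C[C@@](O)(C=C)[C@H](O)C1
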